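## Structural features

The target consists of two 2-(4-hydroxyphenyl)chromane-3,7,8-triol units, each with a catechol ring A, a pyran ring C and a 4-hydroxyphenyl ring B. They are joined by one ether oxygen between their C4 atoms, so each C4 is a secondary benzylic ether carbon ortho to O1 and para to the C7 oxygen. Each unit has the contiguous triad C2–C3–C4; both units are (3R,4R) with the C3 and C4 oxygens cis, while unit A is 2R (2,3-cis) and unit B is 2S (2,3-trans). The halves are therefore constitutionally identical and differ only at C2, so it does not matter which half ends as unit A. Fragile points are the catechols (oxidation, worst in base), the C4–O–C4 ether (ionisation by acid or Lewis acid, hydrogenolysis) and the benzylic C2–O1 bonds para to the ring B oxygen. The real difficulty is to make two halves that differ at one carbon on a core whose two ends cannot be told apart, without ionising C4. The key step uses the C2–C1' bonds: ring B is added to a C2 aldehyde of each half, and the oxygen on the adjacent C3 (a chelating arylmethyl ether on one half, a non-chelating silyl ether on the other) sets the new C2 carbinol in opposite senses.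

## Logic of the disconnections

23 ⇒ 22 ⇒ 21. Seven O–CH2Ar bonds (six phenolic benzyl, one aliphatic 2-naphthylmethyl) and one O–Si bond are cut. The polyphenol has to appear last and under neutral conditions. The demand is that hydrogenolysis removes only fast-reacting arylmethyl ethers and leaves the C4–O–C4 and C2–O1 bonds alone, which is why the aliphatic ether is 2-naphthylmethyl and the silyl ether is taken off beforehand.

21 ⇒ 20 ⇒ 19. Both O1–C2 bonds are cut, then the two phenolic O–Si bonds. This turns both C rings into a phenol facing a benzylic carbinol and converts the C2 problem into acyclic 1,2-stereocontrol. The forward closure must go with clean inversion at two electron-rich benzylic carbons (erythro to 2,3-cis, threo to 2,3-trans), and the phenols must be freed without touching the C3 silyl ether.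

19 ⇒ 16 + two molecules of 18 (each from 17). Both C2–C1' bonds are cut. Both B rings then come from one aryl nucleophile, used twice, and both C2 centres from the C3 oxygen next door. The two aldehydes of 16 must react with opposite facial sense, which only the two different C3 protecting groups can enforce.

16 ⇒ 15 ⇒ 14 ⇒ 13 ⇒ 12 ⇒ 11. No skeletal bond is cut; oxidation level and protecting groups are adjusted. The gain is a C2-symmetric tetraol as the only stereochemically demanding precursor. The demand is one desymmetrising event (12 to 13) on two homotopic hydroxyls, under conditions that do not move silyl groups, and selective release of the primary hydroxyls.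

11 ⇒ 10 ⇒ 9 ⇒ 8. The C2–O and C3–O bonds of both arms (flavan numbering) are cut back to two vinyl groups, then the ortho O–Si bonds back to O–allyl. Both C3 centres then derive from the C4 centres. The osmylation must be anti to the C4 ether oxygen on both arms, and no other alkene may be present, which forces the allyl-to-silyl exchange before it.

8 ⇒ 7 + 6, and 7 ⇒ 6. The two C4–O bonds are cut. Both C4 centres are then set by one chiral catalyst and the core is C2-symmetric from the start. The forward steps need branched regioselectivity and catalyst control with an ortho-substituted aryl group and a secondary alkoxide, so the ortho substituent must be small and inert to alkoxide (allyl).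

6 ⇒ 5 ⇒ 4 ⇒ 3. The carbonate C–O bond, the ester oxidation level and the C=C bond are taken back to the aldehyde. This is a routine two-carbon homologation that must give the E alkene.

3 ⇒ 2 ⇒ 1. The three aryl O–C ether bonds are cut. The only demand is regioselective dibenzylation at O3 and O4 before the chelated O2 is allylated.

## Other disconnections considered

Alternative 1: The cut is the C3=C4 double bond of a 4-alkoxy-2H-chromene standing in for ring C of unit B. In the forward step ester A2 (the C4 benzoate of a complete all-cis half, its benzoate ring carrying a 1-arylallyl ether on the ortho oxygen) is treated with excess Cp2Ti(CH2)ClAlMe2. Carbonyl methylenation is followed by ring closure of the enol ether onto the vinyl group, giving chromene A1.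
- In its favour: the interflavanyl oxygen is installed by simple acylation, and C2 of unit B is set by catalyst-controlled allylation of a phenol. No benzylic displacement is needed for unit B. On these points it is equal to or better than the chosen plan.
- Against it: A1 still lacks the C3 hydroxyl and C4 hydrogen of unit B. Hydroboration adds H and OH syn, which would place the C4 oxygen trans to the new C3 hydroxyl, whereas the target needs 3,4-cis. An epoxidation and reductive opening at a ketal-like carbon would be needed, with no assured facial course. A2 also presupposes that the all-cis half has been made in full, and a large excess of a Lewis-acidic titanium–aluminium reagent meets a hindered, ionisable benzylic ester.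
- Comparison: on structure it handles the ether bond and C2 of unit B more securely. On mechanism the chosen plan sets C3 and C4 of both units in one dihydroxylation and needs no hydration of an enol ether. In step economy the alternative is the longer one, because one half must be finished before the other is begun.

Alternative 2: The cuts are C5–C6 and C4a–C8a of both A rings. In the forward step the bis(vinylstannane) ether A4 undergoes twofold Stille coupling with chlorocyclobutenone A5 (Pd2(dba)3, tri(2-furyl)phosphine). Thermal 4π opening to a dienylketene and 6π closure then give bis-phenol A3.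
- In its favour: the C8a phenols appear free and in the right place, so no protecting group is needed on the cyclising oxygen. The chosen route pays an allyl-to-silyl exchange and a selective desilylation for this, so here the alternative is better. The regioselective protection of a trihydroxybenzaldehyde is also avoided.
- Against it: A4 must already contain all six stereocentres, including two C2 carbinols of opposite relative configuration. They would have to be built without the aryl groups that make the iridium etherification and the anti osmylation work. Two equivalents of tin and a sensitive 4-chlorocyclobutenone are needed, and the substrate with its allylic ether and silyl ethers must survive thermolysis. A3 is still closed by the same double Mitsunobu reaction.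
- Comparison: the end-game is the same, so the two plans are equal there. Mechanistically the pericyclic cascade is regiospecific, which is a point in its favour. Structurally the C2 problem is only moved upstream, and building two arenes de novo makes the route clearly longer.

Alternative 3: The cuts are both O1–C8a bonds of a C2-symmetric dimer. In the forward step dibromo diol A7 is cyclised with CuI, 3,4,7,8-tetramethyl-1,10-phenanthroline and Cs2CO3. Each C2 alkoxide couples with its aryl bromide with retention, giving all-cis dimer A6; one C2 is then epimerised.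
- In its favour: every step before the end is two-directional. Both carbinols are threo and come from the more reliable chelation-controlled addition. No desymmetrising protection is needed, and the closure does not activate the ionisable benzylic carbinol. On symmetry, step economy up to the dimer and closure mechanism it is equal to or better than the chosen plan.
- Against it: epimerising one of two homotopic C2 centres needs a free 4'-hydroxyl and base (ring opening to a quinone methide). It is an equilibrium that cannot distinguish the two units, so cis–cis, cis–trans and trans–trans dimers are all expected. The aryl bromide is flanked by two ortho substituents.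
- Comparison: the chosen plan also has one unselective event, the mono-alkylation of 12. That event is early and irreversible, on robust material that can be recycled. The alternative leaves it to the last stage on the complete dimer.

Key step: step 16

Remarks on the chemistry (one line each):
- Choice of the ortho protecting group: an allyl ether on the ring A ortho oxygen cannot be carried through osmylation of the vinyl groups, because all four alkenes would be monosubstituted allylic ethers. A silyl ether there cannot be carried through the iridium etherification either, since the benzylic alkoxide would take it by 1,5 O-to-O shift. The ortho oxygens are therefore allyl ethers in 3–8 and TBS ethers in 10–19.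
- The chelating C3 ether is 2-naphthylmethyl (NAP), a benzyl-type ether. It acts like a benzyl ether in the key step, is hydrogenolysed faster than an aliphatic benzyl ether, and can alternatively be removed with DDQ.
- The two arms of 11 and 12 are homotopic, so one desymmetrising step (step 12) is unavoidable.
- Assumption: the sense of the iridium steps is assigned by analogy with cinnamyl carbonates and oxygen nucleophiles; the antipode of L would be used if the ortho-alkoxy group reversed it.
- Abbreviations: Ar = 3,4-bis(benzyloxy)-2-(tert-butyldimethylsilyloxy)phenyl; Ar' = 3,4-bis(benzyloxy)-2-hydroxyphenyl; TBS = tert-butyldimethylsilyl; L = (Sa,S,S)-O,O'-(1,1'-binaphthalene-2,2'-diyl) N,N-bis[1-(2-methoxyphenyl)ethyl]phosphoramidite. Flavan numbering (C2, C3, C4) is used for the acyclic arms in the explanations.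

## Route

Step 1
Reactants: 1 2,3,4-trihydroxybenzaldehyde
Product: 2 3,4-bis(benzyloxy)-2-hydroxybenzaldehyde
Conditions: BnBr (2.05 equiv), K2CO3 (2.1 equiv), DMF, rt
Reagents that add atoms: benzyl bromide, BrCc1ccccc1
Why: Williamson etherification; the C2 hydroxyl is hydrogen-bonded to the formyl group and its phenoxide is the least nucleophilic, so O4 and O3 are alkylated first, as in the classical selective dibenzylation of 2,3,4-trihydroxyaryl carbonyl compounds.

Step 2
Reactants: 2 3,4-bis(benzyloxy)-2-hydroxybenzaldehyde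
Product: 3 2-(allyloxy)-3,4-bis(benzyloxy)benzaldehyde
Conditions: allyl bromide (1.5 equiv), K2CO3, DMF, 50 °C
Reagents that add atoms: allyl bromide, C=CCBr
Why: Williamson etherification of the remaining chelated phenol under slightly more forcing conditions; the allyl ether is small, inert to alkoxides and removable by palladium catalysis.

Step 3
Reactants: 3 2-(allyloxy)-3,4-bis(benzyloxy)benzaldehyde
Product: 4 ethyl (E)-3-[2-(allyloxy)-3,4-bis(benzyloxy)phenyl]prop-2-enoate
Conditions: (EtO)2P(O)CH2CO2Et, NaH, THF, 0 °C to rt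
Reagents that add atoms: triethyl phosphonoacetate, CCOC(=O)CP(=O)(OCC)OCC
Why: Horner–Wadsworth–Emmons olefination of a non-enolisable aryl aldehyde; the stabilised phosphonate anion gives the E enoate.

Step 4
Reactants: 4 ethyl (E)-3-[2-(allyloxy)-3,4-bis(benzyloxy)phenyl]prop-2-enoate
Product: 5 (E)-3-[2-(allyloxy)-3,4-bis(benzyloxy)phenyl]prop-2-en-1-ol
Conditions: i-Bu2AlH (2.3 equiv), CH2Cl2, −78 °C; aq. potassium sodium tartrate
Reagents that add atoms: none
Why: 1,2-reduction of the enoate to the allylic alcohol; aryl ethers and the alkene are untouched at low temperature.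

Step 5
Reactants: 5 (E)-3-[2-(allyloxy)-3,4-bis(benzyloxy)phenyl]prop-2-en-1-ol
Product: 6 (E)-3-[2-(allyloxy)-3,4-bis(benzyloxy)phenyl]allyl methyl carbonate
Conditions: ClCO2Me, pyridine, CH2Cl2, 0 °C
Reagents that add atoms: methyl chloroformate, COC(=O)Cl
Why: O-acylation; the methyl carbonate is the standard leaving group for iridium-catalysed allylic substitution.

Step 6
Reactants: 6 (E)-3-[2-(allyloxy)-3,4-bis(benzyloxy)phenyl]allyl methyl carbonate
Product: 7 (S)-1-[2-(allyloxy)-3,4-bis(benzyloxy)phenyl]prop-2-en-1-ol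
Conditions: [Ir(cod)Cl]2 (2 mol%), L (4 mol%), n-PrNH2 (catalyst activation), KHCO3 (3 equiv), CH2Cl2–H2O, rt
Reagents that add atoms: potassium hydrogen carbonate, [K+].OC([O-])=O
Why: Iridium-catalysed allylic substitution in which hydrogen carbonate serves as a hydroxide equivalent, CO2 being lost after the C–O bond has formed. The cyclometalated iridium–phosphoramidite catalyst directs attack to the aryl-bearing allyl terminus and sets the (S) centre, the future C4, by catalyst control.

Step 7
Reactants: 7 (S)-1-[2-(allyloxy)-3,4-bis(benzyloxy)phenyl]prop-2-en-1-ol; 6 (E)-3-[2-(allyloxy)-3,4-bis(benzyloxy)phenyl]allyl methyl carbonate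
Product: 8 bis{(S)-1-[2-(allyloxy)-3,4-bis(benzyloxy)phenyl]allyl} ether
Conditions: 7 (1.3 equiv), n-BuLi, THF, −78 to 0 °C; CuI, rt; then 6, [Ir(cod)Cl]2 (2 mol%), L (4 mol%), THF, rt
Reagents that add atoms: none
Why: Iridium-catalysed allylic etherification with a secondary copper alkoxide (ROCu), a known way to diastereomerically defined bis(allyl) ethers. Branched-selective attack under catalyst control sets the second (S) centre and gives the C2-symmetric ether; the aryl allyl ethers and the product dialkyl ether are not ionised by the catalyst.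

Step 8
Reactants: 8 bis{(S)-1-[2-(allyloxy)-3,4-bis(benzyloxy)phenyl]allyl} ether
Product: 9 bis{(S)-1-[3,4-bis(benzyloxy)-2-hydroxyphenyl]allyl} ether
Conditions: Pd(PPh3)4 (5 mol%), morpholine (10 equiv), THF, rt
Reagents that add atoms: none
Why: Tsuji–Trost deallylation; zerovalent palladium ionises only the aryl allyl ethers (phenoxide leaving group) and morpholine traps the allyl fragment, while the central dialkyl ether with its alkoxide leaving group stays intact.

Step 9
Reactants: 9 bis{(S)-1-[3,4-bis(benzyloxy)-2-hydroxyphenyl]allyl} ether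
Product: 10 bis{(S)-1-[3,4-bis(benzyloxy)-2-(tert-butyldimethylsilyloxy)phenyl]allyl} ether
Conditions: TBSCl (3 equiv), imidazole (6 equiv), DMF, rt
Reagents that add atoms: tert-butyldimethylsilyl chloride, CC(C)(C)[Si](C)(C)Cl
Why: O-silylation of the two phenols; from here the only alkenes left are the two vinyl groups, and no alkoxide is generated next to the aryl silyl ethers before they are removed.

Step 10
Reactants: 10 bis{(S)-1-[3,4-bis(benzyloxy)-2-(tert-butyldimethylsilyloxy)phenyl]allyl} ether
Product: 11 (2S,2'S,3R,3'R)-3,3'-oxybis(3-Ar-propane-1,2-diol)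
Conditions: OsO4 (4 mol%), (DHQD)2PHAL (8 mol%), NMO (3 equiv), acetone–H2O, 0 °C to rt; aq. Na2SO3
Reagents that add atoms: osmium tetroxide (catalytic oxygen carrier), O=[Os](=O)(=O)=O; N-methylmorpholine N-oxide, C[N+]1([O-])CCOCC1; water, O
Why: Ligand-accelerated catalytic dihydroxylation (Sharpless type) of both vinyl groups. Osmylation of an allylic ether takes place anti to the allylic C–O bond (erythro rule), and the face preference of (DHQD)2PHAL for a monosubstituted alkene is predicted to reinforce it, so each new carbinol (future C3) is anti to the C4 ether oxygen.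

Step 11
Reactants: 11 (2S,2'S,3R,3'R)-3,3'-oxybis(3-Ar-propane-1,2-diol)
Product: 12 (2S,2'S,3R,3'R)-3,3'-oxybis[3-Ar-1-(tert-butyldimethylsilyloxy)propan-2-ol]
Conditions: TBSCl (2.2 equiv), imidazole, CH2Cl2, 0 °C
Reagents that add atoms: tert-butyldimethylsilyl chloride, CC(C)(C)[Si](C)(C)Cl
Why: Selective silylation of the two primary hydroxyls; the secondary ones are shielded by the neighbouring aryl-bearing carbon.

Step 12
Reactants: 12 (2S,2'S,3R,3'R)-3,3'-oxybis[3-Ar-1-(tert-butyldimethylsilyloxy)propan-2-ol]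
Product: 13 (2S,3R)-3-Ar-3-{[(1R,2S)-1-Ar-3-(tert-butyldimethylsilyloxy)-2-(naphthalen-2-ylmethoxy)propyl]oxy}-1-(tert-butyldimethylsilyloxy)propan-2-ol
Conditions: 2-(bromomethyl)naphthalene (1.1 equiv), Ag2O (1.5 equiv), KI (cat.), CH2Cl2–DMF, rt, dark; recovered 12 recycled
Reagents that add atoms: 2-(bromomethyl)naphthalene, BrCc1ccc2ccccc2c1
Why: Ag2O-mediated Williamson-type mono-alkylation; the two hydroxyls are homotopic, so alkylation of either gives 13, and the neutral medium avoids 1,2-silyl migration. The HO–C–C–O–C–C–OH array resembles diethylene glycol, a class for which Ag2O favours mono-ethers, but at worst the step is statistical with recycling.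

Step 13
Reactants: 13 (2S,3R)-3-Ar-3-{[(1R,2S)-1-Ar-3-(tert-butyldimethylsilyloxy)-2-(naphthalen-2-ylmethoxy)propyl]oxy}-1-(tert-butyldimethylsilyloxy)propan-2-ol
Product: 14 (1R,2S)-1-Ar-2,3-bis(tert-butyldimethylsilyloxy)propyl (1R,2S)-1-Ar-3-(tert-butyldimethylsilyloxy)-2-(naphthalen-2-ylmethoxy)propyl ether
Conditions: TBSOTf (1.5 equiv), 2,6-lutidine (3 equiv), CH2Cl2, −78 to 0 °C
Reagents that add atoms: tert-butyldimethylsilyl triflate, CC(C)(C)[Si](C)(C)OS(=O)(=O)C(F)(F)F
Why: Silylation of the remaining hindered secondary hydroxyl with the reactive triflate under buffered conditions; this installs the non-chelating C3 group of the second arm.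

Step 14
Reactants: 14 (1R,2S)-1-Ar-2,3-bis(tert-butyldimethylsilyloxy)propyl (1R,2S)-1-Ar-3-(tert-butyldimethylsilyloxy)-2-(naphthalen-2-ylmethoxy)propyl ether
Product: 15 (2S,3R)-3-Ar-3-{[(1R,2S)-1-Ar-3-hydroxy-2-(naphthalen-2-ylmethoxy)propyl]oxy}-2-(tert-butyldimethylsilyloxy)propan-1-ol
Conditions: HF·pyridine, pyridine, THF, 0 °C
Reagents that add atoms: none
Why: Selective desilylation; under buffered acidic fluoride, primary alkyl TBS ethers are cleaved faster than the hindered secondary alkyl and the di-ortho-substituted aryl TBS ethers.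

Step 15
Reactants: 15 (2S,3R)-3-Ar-3-{[(1R,2S)-1-Ar-3-hydroxy-2-(naphthalen-2-ylmethoxy)propyl]oxy}-2-(tert-butyldimethylsilyloxy)propan-1-ol
Product: 16 (2R,3R)-3-Ar-3-{[(1R,2R)-1-Ar-2-(naphthalen-2-ylmethoxy)-3-oxopropyl]oxy}-2-(tert-butyldimethylsilyloxy)propanal
Conditions: Dess–Martin periodinane (3 equiv), NaHCO3, CH2Cl2, 0 °C to rt; filtered and used without chromatography
Reagents that add atoms: none
Why: Dess–Martin oxidation of both primary alcohols under buffered, non-basic conditions, so the α-oxygenated aldehydes do not epimerise. The α-carbons become (R) only because the formyl group now outranks the benzylic carbon; their geometry is unchanged.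

Step 16
Reactants: 16 (2R,3R)-3-Ar-3-{[(1R,2R)-1-Ar-2-(naphthalen-2-ylmethoxy)-3-oxopropyl]oxy}-2-(tert-butyldimethylsilyloxy)propanal; 17 1-(benzyloxy)-4-bromobenzene
Product: 19 (1S,2S,3R)-3-Ar-1-[4-(benzyloxy)phenyl]-3-{[(1R,2S,3R)-1-Ar-3-[4-(benzyloxy)phenyl]-3-hydroxy-2-(naphthalen-2-ylmethoxy)propyl]oxy}-2-(tert-butyldimethylsilyloxy)propan-1-ol, via 4-(benzyloxy)phenylmagnesium bromide 18 (not isolated)
Conditions: 17 (3.3 equiv), Mg (3.6 equiv), THF, 40 °C (gives 18, about 1 M); 16 (1 equiv), MgBr2·OEt2 (1.2 equiv), CH2Cl2, −78 °C; then 18 (3 equiv, of which 2 equiv are consumed), −78 °C; aq. NH4Cl at −78 °C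
Reagents that add atoms: 4-(benzyloxy)phenylmagnesium bromide (second molar equivalent of 18), Br[Mg]c1ccc(OCc2ccccc2)cc1
Why: Each of the two formyl groups undergoes 1,2-addition of one molecule of 18, so two molar equivalents of the aryl reagent are built into 19 and a third is held in excess; the closest known reaction types are chelation-controlled addition of Grignard reagents to α-alkoxy aldehydes and Felkin–Anh addition to α-silyloxy aldehydes. On the naphthylmethoxy arm magnesium bridges the carbonyl and ether oxygens in a five-membered chelate, and the aryl group enters on the face away from the C4 substituent, which gives the threo (1R,2S) carbinol. On the silyloxy arm the bulky, weakly basic TBS ether cannot chelate, the C–OSi bond lies anti to the incoming nucleophile, and attack past the α-hydrogen gives the erythro (1S,2S) carbinol. No ring is closed; two C–C bonds and two stereocentres are formed. The step needs opposite 1,2-induction at two otherwise identical aldehydes, and only the C3 protecting groups provide it. MgBr2·OEt2 in CH2Cl2 with little THF strengthens the chelate without making the silyl ether a ligand, and the chelated aldehyde is also the more electrophilic one. Quenching at −78 °C avoids α-epimerisation and 1,2-silyl migration in the magnesium alkoxides.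

Step 17
Reactants: 19 (1S,2S,3R)-3-Ar-1-[4-(benzyloxy)phenyl]-3-{[(1R,2S,3R)-1-Ar-3-[4-(benzyloxy)phenyl]-3-hydroxy-2-(naphthalen-2-ylmethoxy)propyl]oxy}-2-(tert-butyldimethylsilyloxy)propan-1-ol
Product: 20 (1S,2S,3R)-3-Ar'-1-[4-(benzyloxy)phenyl]-3-{[(1R,2S,3R)-1-Ar'-3-[4-(benzyloxy)phenyl]-3-hydroxy-2-(naphthalen-2-ylmethoxy)propyl]oxy}-2-(tert-butyldimethylsilyloxy)propan-1-ol
Conditions: TBAF (2.2 equiv), AcOH (2.2 equiv), THF, 0 °C
Reagents that add atoms: none
Why: Buffered fluoride cleaves the two phenolic silyl ethers much faster than the hindered secondary alkyl silyl ether; the buffer keeps alkoxides from forming, so the C3 silyl group does not migrate to the adjacent C2 hydroxyl.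

Step 18
Reactants: 20 (1S,2S,3R)-3-Ar'-1-[4-(benzyloxy)phenyl]-3-{[(1R,2S,3R)-1-Ar'-3-[4-(benzyloxy)phenyl]-3-hydroxy-2-(naphthalen-2-ylmethoxy)propyl]oxy}-2-(tert-butyldimethylsilyloxy)propan-1-ol
Product: 21 (2R,3R,4R)-7,8-bis(benzyloxy)-2-[4-(benzyloxy)phenyl]-3-(tert-butyldimethylsilyloxy)-4-{[(2S,3R,4R)-7,8-bis(benzyloxy)-2-[4-(benzyloxy)phenyl]-3-(naphthalen-2-ylmethoxy)chroman-4-yl]oxy}chromane
Conditions: PPh3 (4 equiv), DIAD (4 equiv), toluene (high dilution), 0 °C to rt
Reagents that add atoms: none
Why: Twofold intramolecular Mitsunobu etherification (6-exo-tet), a closure known for 2-arylchromans with electron-rich B rings. Each phenol displaces the oxyphosphonium of its own benzylic carbinol with inversion, so the erythro arm gives the 2,3-cis ring and the threo arm the 2,3-trans ring; with both C3 oxygens protected neither epoxide nor five-membered ring formation can compete.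

Step 19
Reactants: 21 (2R,3R,4R)-7,8-bis(benzyloxy)-2-[4-(benzyloxy)phenyl]-3-(tert-butyldimethylsilyloxy)-4-{[(2S,3R,4R)-7,8-bis(benzyloxy)-2-[4-(benzyloxy)phenyl]-3-(naphthalen-2-ylmethoxy)chroman-4-yl]oxy}chromane
Product: 22 (2R,3R,4R)-7,8-bis(benzyloxy)-2-[4-(benzyloxy)phenyl]-4-{[(2S,3R,4R)-7,8-bis(benzyloxy)-2-[4-(benzyloxy)phenyl]-3-(naphthalen-2-ylmethoxy)chroman-4-yl]oxy}chroman-3-ol
Conditions: TBAF (3 equiv), THF, rt
Reagents that add atoms: none
Why: Fluoride cleavage of the remaining secondary silyl ether; the non-acidic medium spares the C4–O–C4 ether.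

Step 20
Reactants: 22 (2R,3R,4R)-7,8-bis(benzyloxy)-2-[4-(benzyloxy)phenyl]-4-{[(2S,3R,4R)-7,8-bis(benzyloxy)-2-[4-(benzyloxy)phenyl]-3-(naphthalen-2-ylmethoxy)chroman-4-yl]oxy}chroman-3-ol
Product: 23 (2R,3R,4R)-2-(4-hydroxyphenyl)-4-{[(2S,3R,4R)-3,7,8-trihydroxy-2-(4-hydroxyphenyl)chroman-4-yl]oxy}chromane-3,7,8-triol
Conditions: H2 (1 atm), Pd(OH)2/C, THF–MeOH, rt; stopped when debenzylation is complete; work-up under argon
Reagents that add atoms: none
Why: Neutral hydrogenolysis of six phenolic benzyl ethers and the 2-naphthylmethyl ether, the arylmethyl classes that react fastest. The hindered dialkyl benzylic C4–O and C2–O bonds should react far more slowly, and no stereocentre is touched.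

## Compound list

1 | 2,3,4-trihydroxybenzaldehyde | O=Cc1ccc(O)c(O)c1O | starting material
2 | 3,4-bis(benzyloxy)-2-hydroxybenzaldehyde | O=Cc1ccc(OCc9ccccc9)c(OCc9ccccc9)c1O | intermediate
3 | 2-(allyloxy)-3,4-bis(benzyloxy)benzaldehyde | O=Cc1ccc(OCc9ccccc9)c(OCc9ccccc9)c1OCC=C | intermediate
4 | ethyl (E)-3-[2-(allyloxy)-3,4-bis(benzyloxy)phenyl]prop-2-enoate | CCOC(=O)/C=C/c1ccc(OCc9ccccc9)c(OCc9ccccc9)c1OCC=C | intermediate
5 | (E)-3-[2-(allyloxy)-3,4-bis(benzyloxy)phenyl]prop-2-en-1-ol | OC/C=C/c1ccc(OCc9ccccc9)c(OCc9ccccc9)c1OCC=C | intermediate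
6 | (E)-3-[2-(allyloxy)-3,4-bis(benzyloxy)phenyl]allyl methyl carbonate | COC(=O)OC/C=C/c1ccc(OCc9ccccc9)c(OCc9ccccc9)c1OCC=C | intermediate
7 | (S)-1-[2-(allyloxy)-3,4-bis(benzyloxy)phenyl]prop-2-en-1-ol | O[C@@H](C=C)c1ccc(OCc9ccccc9)c(OCc9ccccc9)c1OCC=C | intermediate
8 | bis{(S)-1-[2-(allyloxy)-3,4-bis(benzyloxy)phenyl]allyl} ether | C=C[C@@H](c1ccc(OCc9ccccc9)c(OCc9ccccc9)c1OCC=C)O[C@@H](C=C)c1ccc(OCc9ccccc9)c(OCc9ccccc9)c1OCC=C | intermediate
9 | bis{(S)-1-[3,4-bis(benzyloxy)-2-hydroxyphenyl]allyl} ether | C=C[C@@H](c1ccc(OCc9ccccc9)c(OCc9ccccc9)c1O)O[C@@H](C=C)c1ccc(OCc9ccccc9)c(OCc9ccccc9)c1O | intermediate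
10 | bis{(S)-1-[3,4-bis(benzyloxy)-2-(tert-butyldimethylsilyloxy)phenyl]allyl} ether | C=C[C@@H](c1ccc(OCc9ccccc9)c(OCc9ccccc9)c1O[Si](C)(C)C(C)(C)C)O[C@@H](C=C)c1ccc(OCc9ccccc9)c(OCc9ccccc9)c1O[Si](C)(C)C(C)(C)C | intermediate
11 | (2S,2'S,3R,3'R)-3,3'-oxybis(3-Ar-propane-1,2-diol), C2-symmetric tetraol | OC[C@H](O)[C@@H](c1ccc(OCc9ccccc9)c(OCc9ccccc9)c1O[Si](C)(C)C(C)(C)C)O[C@H](c1ccc(OCc9ccccc9)c(OCc9ccccc9)c1O[Si](C)(C)C(C)(C)C)[C@@H](O)CO | intermediate
12 | (2S,2'S,3R,3'R)-3,3'-oxybis[3-Ar-1-(tert-butyldimethylsilyloxy)propan-2-ol] | CC(C)(C)[Si](C)(C)OC[C@H](O)[C@@H](c1ccc(OCc9ccccc9)c(OCc9ccccc9)c1O[Si](C)(C)C(C)(C)C)O[C@H](c1ccc(OCc9ccccc9)c(OCc9ccccc9)c1O[Si](C)(C)C(C)(C)C)[C@@H](O)CO[Si](C)(C)C(C)(C)C | intermediate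
13 | (2S,3R)-3-Ar-3-{[(1R,2S)-1-Ar-3-(tert-butyldimethylsilyloxy)-2-(naphthalen-2-ylmethoxy)propyl]oxy}-1-(tert-butyldimethylsilyloxy)propan-2-ol | CC(C)(C)[Si](C)(C)OC[C@H](O)[C@@H](c1ccc(OCc9ccccc9)c(OCc9ccccc9)c1O[Si](C)(C)C(C)(C)C)O[C@H](c1ccc(OCc9ccccc9)c(OCc9ccccc9)c1O[Si](C)(C)C(C)(C)C)[C@@H](OCc7ccc8ccccc8c7)CO[Si](C)(C)C(C)(C)C | intermediate
14 | (1R,2S)-1-Ar-2,3-bis(tert-butyldimethylsilyloxy)propyl (1R,2S)-1-Ar-3-(tert-butyldimethylsilyloxy)-2-(naphthalen-2-ylmethoxy)propyl ether | CC(C)(C)[Si](C)(C)OC[C@H](O[Si](C)(C)C(C)(C)C)[C@@H](c1ccc(OCc9ccccc9)c(OCc9ccccc9)c1O[Si](C)(C)C(C)(C)C)O[C@H](c1ccc(OCc9ccccc9)c(OCc9ccccc9)c1O[Si](C)(C)C(C)(C)C)[C@@H](OCc7ccc8ccccc8c7)CO[Si](C)(C)C(C)(C)C | intermediate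
15 | (2S,3R)-3-Ar-3-{[(1R,2S)-1-Ar-3-hydroxy-2-(naphthalen-2-ylmethoxy)propyl]oxy}-2-(tert-butyldimethylsilyloxy)propan-1-ol | OC[C@H](O[Si](C)(C)C(C)(C)C)[C@@H](c1ccc(OCc9ccccc9)c(OCc9ccccc9)c1O[Si](C)(C)C(C)(C)C)O[C@H](c1ccc(OCc9ccccc9)c(OCc9ccccc9)c1O[Si](C)(C)C(C)(C)C)[C@@H](OCc7ccc8ccccc8c7)CO | intermediate
16 | (2R,3R)-3-Ar-3-{[(1R,2R)-1-Ar-2-(naphthalen-2-ylmethoxy)-3-oxopropyl]oxy}-2-(tert-butyldimethylsilyloxy)propanal, ether-linked dialdehyde | O=C[C@H](O[Si](C)(C)C(C)(C)C)[C@@H](c1ccc(OCc9ccccc9)c(OCc9ccccc9)c1O[Si](C)(C)C(C)(C)C)O[C@H](c1ccc(OCc9ccccc9)c(OCc9ccccc9)c1O[Si](C)(C)C(C)(C)C)[C@@H](OCc7ccc8ccccc8c7)C=O | intermediate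
17 | 1-(benzyloxy)-4-bromobenzene | Brc1ccc(OCc2ccccc2)cc1 | starting material
18 | 4-(benzyloxy)phenylmagnesium bromide | Br[Mg]c1ccc(OCc2ccccc2)cc1 | intermediate
19 | (1S,2S,3R)-3-Ar-1-[4-(benzyloxy)phenyl]-3-{[(1R,2S,3R)-1-Ar-3-[4-(benzyloxy)phenyl]-3-hydroxy-2-(naphthalen-2-ylmethoxy)propyl]oxy}-2-(tert-butyldimethylsilyloxy)propan-1-ol, erythro silyloxy arm and threo naphthylmethoxy arm | c9ccccc9COc1ccc([C@H](O)[C@H](O[Si](C)(C)C(C)(C)C)[C@@H](c2ccc(OCc9ccccc9)c(OCc9ccccc9)c2O[Si](C)(C)C(C)(C)C)O[C@H](c2ccc(OCc9ccccc9)c(OCc9ccccc9)c2O[Si](C)(C)C(C)(C)C)[C@@H](OCc7ccc8ccccc8c7)[C@H](O)c2ccc(OCc9ccccc9)cc2)cc1 | intermediate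
20 | (1S,2S,3R)-3-Ar'-1-[4-(benzyloxy)phenyl]-3-{[(1R,2S,3R)-1-Ar'-3-[4-(benzyloxy)phenyl]-3-hydroxy-2-(naphthalen-2-ylmethoxy)propyl]oxy}-2-(tert-butyldimethylsilyloxy)propan-1-ol, bis-phenol | c9ccccc9COc1ccc([C@H](O)[C@H](O[Si](C)(C)C(C)(C)C)[C@@H](c2ccc(OCc9ccccc9)c(OCc9ccccc9)c2O)O[C@H](c2ccc(OCc9ccccc9)c(OCc9ccccc9)c2O)[C@@H](OCc7ccc8ccccc8c7)[C@H](O)c2ccc(OCc9ccccc9)cc2)cc1 | intermediate
21 | (2R,3R,4R)-7,8-bis(benzyloxy)-2-[4-(benzyloxy)phenyl]-3-(tert-butyldimethylsilyloxy)-4-{[(2S,3R,4R)-7,8-bis(benzyloxy)-2-[4-(benzyloxy)phenyl]-3-(naphthalen-2-ylmethoxy)chroman-4-yl]oxy}chromane | c9ccccc9COc1ccc([C@H]2Oc3c(ccc(OCc9ccccc9)c3OCc9ccccc9)[C@@H](O[C@@H]3c4ccc(OCc9ccccc9)c(OCc9ccccc9)c4O[C@@H](c4ccc(OCc9ccccc9)cc4)[C@@H]3OCc7ccc8ccccc8c7)[C@H]2O[Si](C)(C)C(C)(C)C)cc1 | intermediate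
22 | (2R,3R,4R)-7,8-bis(benzyloxy)-2-[4-(benzyloxy)phenyl]-4-{[(2S,3R,4R)-7,8-bis(benzyloxy)-2-[4-(benzyloxy)phenyl]-3-(naphthalen-2-ylmethoxy)chroman-4-yl]oxy}chroman-3-ol | c9ccccc9COc1ccc([C@H]2Oc3c(ccc(OCc9ccccc9)c3OCc9ccccc9)[C@@H](O[C@@H]3c4ccc(OCc9ccccc9)c(OCc9ccccc9)c4O[C@@H](c4ccc(OCc9ccccc9)cc4)[C@@H]3OCc7ccc8ccccc8c7)[C@H]2O)cc1 | intermediate
23 | (2R,3R,4R)-2-(4-hydroxyphenyl)-4-{[(2S,3R,4R)-3,7,8-trihydroxy-2-(4-hydroxyphenyl)chroman-4-yl]oxy}chromane-3,7,8-triol | Oc1ccc([C@H]2Oc3c(ccc(O)c3O)[C@@H](O[C@@H]3c4ccc(O)c(O)c4O[C@@H](c4ccc(O)cc4)[C@@H]3O)[C@H]2O)cc1 | target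

## Step count and least certain steps

Total: 20 steps. Longest linear sequence: 20 steps (1 to 23). Compound 17 enters in step 16 through 18, which is made in the flask; two molecules of 18 are built into 19.

Step 16 (key step). The most likely failure is poor facial selectivity at the silyloxy aldehyde. Felkin–Anh preference with an aryl Grignard reagent is intrinsically modest. The β-ether oxygen together with the added MgBr2 could open a competing six-membered chelate, and the anti relationship of the α- and β-oxygens is the less favourable case for non-chelation control. Fallback: the two additions are run separately with different metals. It sets out from 16 and comes back at 19. One equivalent of 18 with MgBr2·OEt2 in CH2Cl2 at −78 °C should react only at the chelated, rate-accelerated formyl group and give the mono-adduct hydroxy aldehyde F1. A further portion of 18 is transmetalated with ClTi(OiPr)3 (THF, −78 °C) to the aryltitanium reagent [4-(benzyloxy)phenyl]tri(propan-2-yloxy)titanium F2. F2 does not chelate and should add to the remaining formyl group of F1 (THF, −78 to −20 °C) with Felkin–Anh selectivity, to give 19.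

Step 7. The most likely failure is sluggish attack of the hindered secondary copper alkoxide on the ortho-substituted allyl–iridium intermediate, with loss of branched selectivity and of catalyst control over the new centre. Fallback: a stereospecific substitution replaces the enantioselective one. It sets out from 7 and comes back at 8. Part of 7 is converted (n-BuLi, Boc2O, THF, −78 °C) into its branched tert-butyl carbonate F3. F3 is then coupled with the copper alkoxide of 7 (LiN(SiMe3)2, CuI) under RhCl(PPh3)3/P(OMe)3 catalysis, which substitutes with net retention at the allylic carbon and so transfers the configuration of 7 to both centres of 8.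

Step 10. The most likely failure is incomplete anti selectivity: with two alkenes any leakage is compounded, and the di-ortho-substituted aryl group on the allylic carbon may oppose the face the ligand prefers. Fallback: C3 is corrected after the event by oxidation and chelation-controlled reduction. It sets out from 12 (then a mixture of C3 epimers) and comes back to 12. Dess–Martin oxidation of both secondary carbinols gives the diketone F4. Reduction of F4 with Zn(BH4)2 (Et2O, −30 °C) through a chelate between each ketone and the adjacent C4 ether oxygen delivers hydride anti to the C4 aryl group and returns the anti,anti diol 12; the ketone must be kept cold and neutral to protect the C4 centre.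

Step 18. The most likely failure is partial ionisation of the activated 4-benzyloxybenzylic oxyphosphonium, so that inversion at C2 is no longer clean; this is worst on the arm that must close to the less stable 2,3-cis ring. Elimination is a second risk. Fallback: closure with retention, which never activates the carbinol. Because the halves differ only at C2, this gives the same target with the roles of the arms exchanged. It sets out from 20 and comes back at 23. The phenols are converted with PhNTf2 and K2CO3 into the bis(aryl triflate) F5. Intramolecular aryl C–O coupling (Pd(OAc)2, 2-(di-tert-butylphosphino)-2',4',6'-triisopropylbiphenyl, Cs2CO3, toluene, 80 °C) gives the dimer F6, in which the silyloxy unit is 2,3-trans and the naphthylmethoxy unit 2,3-cis. TBAF gives the alcohol F7, and hydrogenolysis as in step 20 gives 23.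

Step 20. The most likely failure is hydrogenolysis of the C4–O–C4 ether (benzylic on both sides and activated by the para phenols once the first benzyl groups have gone) while the aliphatic arylmethyl ether is still being removed. Fallback: the aliphatic ether is removed oxidatively first, so that hydrogen only has to cleave phenolic benzyl ethers. It sets out from 22 and comes back at 23. DDQ in CH2Cl2/pH 7 buffer at 0 °C, kept short because DDQ can also attack the benzylic C–H bonds of flavans, cleaves the 2-naphthylmethyl ether and gives the hexa-O-benzyl diol F8. A brief hydrogenolysis of F8 over Pd/C in THF–MeOH then gives 23.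

## Further compounds

F1 | step 16 | (2R,3R)-3-Ar-3-{[(1R,2S,3R)-1-Ar-3-[4-(benzyloxy)phenyl]-3-hydroxy-2-(naphthalen-2-ylmethoxy)propyl]oxy}-2-(tert-butyldimethylsilyloxy)propanal | O=C[C@H](O[Si](C)(C)C(C)(C)C)[C@@H](c2ccc(OCc9ccccc9)c(OCc9ccccc9)c2O[Si](C)(C)C(C)(C)C)O[C@H](c2ccc(OCc9ccccc9)c(OCc9ccccc9)c2O[Si](C)(C)C(C)(C)C)[C@@H](OCc7ccc8ccccc8c7)[C@H](O)c2ccc(OCc9ccccc9)cc2
F2 | step 16 | [4-(benzyloxy)phenyl]tri(propan-2-yloxy)titanium | CC(C)O[Ti](OC(C)C)(OC(C)C)c1ccc(OCc2ccccc2)cc1
F3 | step 7 | (S)-1-[2-(allyloxy)-3,4-bis(benzyloxy)phenyl]allyl tert-butyl carbonate | CC(C)(C)OC(=O)O[C@@H](C=C)c1ccc(OCc9ccccc9)c(OCc9ccccc9)c1OCC=C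
F4 | step 10 | (1R,1'R)-1,1'-oxybis[1-Ar-3-(tert-butyldimethylsilyloxy)propan-2-one] | CC(C)(C)[Si](C)(C)OCC(=O)[C@@H](c1ccc(OCc9ccccc9)c(OCc9ccccc9)c1O[Si](C)(C)C(C)(C)C)O[C@H](c1ccc(OCc9ccccc9)c(OCc9ccccc9)c1O[Si](C)(C)C(C)(C)C)C(=O)CO[Si](C)(C)C(C)(C)C
F5 | step 18 | bis(aryl triflate) of 20 (both phenolic oxygens triflated, configurations as in 20) | c9ccccc9COc1ccc([C@H](O)[C@H](O[Si](C)(C)C(C)(C)C)[C@@H](c2ccc(OCc9ccccc9)c(OCc9ccccc9)c2OS(=O)(=O)C(F)(F)F)O[C@H](c2ccc(OCc9ccccc9)c(OCc9ccccc9)c2OS(=O)(=O)C(F)(F)F)[C@@H](OCc7ccc8ccccc8c7)[C@H](O)c2ccc(OCc9ccccc9)cc2)cc1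
F6 | step 18 | (2S,3R,4R)-7,8-bis(benzyloxy)-2-[4-(benzyloxy)phenyl]-3-(tert-butyldimethylsilyloxy)-4-{[(2R,3R,4R)-7,8-bis(benzyloxy)-2-[4-(benzyloxy)phenyl]-3-(naphthalen-2-ylmethoxy)chroman-4-yl]oxy}chromane | c9ccccc9COc1ccc([C@@H]2Oc3c(ccc(OCc9ccccc9)c3OCc9ccccc9)[C@@H](O[C@@H]3c4ccc(OCc9ccccc9)c(OCc9ccccc9)c4O[C@H](c4ccc(OCc9ccccc9)cc4)[C@@H]3OCc7ccc8ccccc8c7)[C@H]2O[Si](C)(C)C(C)(C)C)cc1
F7 | step 18 | (2S,3R,4R)-7,8-bis(benzyloxy)-2-[4-(benzyloxy)phenyl]-4-{[(2R,3R,4R)-7,8-bis(benzyloxy)-2-[4-(benzyloxy)phenyl]-3-(naphthalen-2-ylmethoxy)chroman-4-yl]oxy}chroman-3-ol | c9ccccc9COc1ccc([C@@H]2Oc3c(ccc(OCc9ccccc9)c3OCc9ccccc9)[C@@H](O[C@@H]3c4ccc(OCc9ccccc9)c(OCc9ccccc9)c4O[C@H](c4ccc(OCc9ccccc9)cc4)[C@@H]3OCc7ccc8ccccc8c7)[C@H]2O)cc1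
F8 | step 20 | (2R,3R,4R)-7,8-bis(benzyloxy)-2-[4-(benzyloxy)phenyl]-4-{[(2S,3R,4R)-7,8-bis(benzyloxy)-2-[4-(benzyloxy)phenyl]-3-hydroxychroman-4-yl]oxy}chroman-3-ol | c9ccccc9COc1ccc([C@H]2Oc3c(ccc(OCc9ccccc9)c3OCc9ccccc9)[C@@H](O[C@@H]3c4ccc(OCc9ccccc9)c(OCc9ccccc9)c4O[C@@H](c4ccc(OCc9ccccc9)cc4)[C@@H]3O)[C@H]2O)cc1
A1 | alternative 1 | all-cis unit A (3,7,8-tri-O-benzyl, 4'-O-benzyl) 4-O-{(2R)-7,8-bis(benzyloxy)-2-[4-(benzyloxy)phenyl]-2H-chromen-4-yl} ether | c9ccccc9COc1ccc([C@H]2Oc3c(ccc(OCc9ccccc9)c3OCc9ccccc9)[C@@H](OC3=C[C@H](c4ccc(OCc9ccccc9)cc4)Oc4c3ccc(OCc9ccccc9)c4OCc9ccccc9)[C@H]2OCc9ccccc9)cc1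
A2 | alternative 1 | all-cis unit A 4-O-[3,4-bis(benzyloxy)-2-({(R)-1-[4-(benzyloxy)phenyl]allyl}oxy)benzoate] | c9ccccc9COc1ccc([C@H]2Oc3c(ccc(OCc9ccccc9)c3OCc9ccccc9)[C@@H](OC(=O)c3ccc(OCc9ccccc9)c(OCc9ccccc9)c3O[C@H](C=C)c3ccc(OCc9ccccc9)cc3)[C@H]2OCc9ccccc9)cc1
A3 | alternative 2 | ether-linked bis[3,4-bis(benzyloxy)-2-hydroxyphenyl] compound with both ring B chains (C2 silyl ethers, C3 benzyl ethers, one erythro and one threo arm) | c9ccccc9COc1ccc([C@H](O[Si](C)(C)C(C)(C)C)[C@H](OCc9ccccc9)[C@@H](c2ccc(OCc9ccccc9)c(OCc9ccccc9)c2O)O[C@H](c2ccc(OCc9ccccc9)c(OCc9ccccc9)c2O)[C@@H](OCc9ccccc9)[C@H](O[Si](C)(C)C(C)(C)C)c2ccc(OCc9ccccc9)cc2)cc1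
A4 | alternative 2 | bis[(E)-3-(tributylstannyl)allyl] ether carrying both ring B chains (C2 silyl ethers, C3 benzyl ethers) | c9ccccc9COc1ccc([C@H](O[Si](C)(C)C(C)(C)C)[C@H](OCc9ccccc9)[C@@H](/C=C/[Sn](CCCC)(CCCC)CCCC)O[C@H](/C=C/[Sn](CCCC)(CCCC)CCCC)[C@@H](OCc9ccccc9)[C@H](O[Si](C)(C)C(C)(C)C)c2ccc(OCc9ccccc9)cc2)cc1
A5 | alternative 2 | 2,3-bis(benzyloxy)-4-chlorocyclobut-2-en-1-one | O=C1C(OCc2ccccc2)=C(OCc2ccccc2)C1Cl
A6 | alternative 3 | protected C2-symmetric all-cis dimer (both units 2R,3R,4R; ring B oxygens as triisopropylsilyl ethers) | CC(C)[Si](C(C)C)(C(C)C)Oc1ccc([C@H]2Oc3c(ccc(OCc9ccccc9)c3OCc9ccccc9)[C@@H](O[C@@H]3c4ccc(OCc9ccccc9)c(OCc9ccccc9)c4O[C@H](c4ccc(O[Si](C(C)C)(C(C)C)C(C)C)cc4)[C@@H]3OCc9ccccc9)[C@H]2OCc9ccccc9)cc1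
A7 | alternative 3 | C2-symmetric threo,threo diol with two 3,4-bis(benzyloxy)-2-bromophenyl groups, C3 benzyl ethers and 4-(triisopropylsilyloxy)phenyl carbinols | CC(C)[Si](C(C)C)(C(C)C)Oc1ccc([C@@H](O)[C@H](OCc9ccccc9)[C@@H](c2ccc(OCc9ccccc9)c(OCc9ccccc9)c2Br)O[C@H](c2ccc(OCc9ccccc9)c(OCc9ccccc9)c2Br)[C@@H](OCc9ccccc9)[C@H](O)c2ccc(O[Si](C(C)C)(C(C)C)C(C)C)cc2)cc1
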